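**Strategy.** Unit B, the 7-hydroxy-2,3-dihydrobenzofuran (primed locants; styryl-bearing unit A unprimed), is opened across its aryl ether bond C7a′–O1′ and its C2′–C3′ bond. This leads to 4-methoxybenzaldehyde and a diarylmethane that carries an enantiopure p-tolylsulfinyl group on C7a′. In one operation that group directs lithiation of the doubly benzylic C3′–H beside C7a′ (the feature exploited), relays its chirality to C3′ during addition to the aldehyde, and then leaves in an ipso-substitution by the new alkoxide, closing the trans ring. Unit A is then built on C5′ by C–H borylation, carbonyl addition and an enantioselective carbene C–H insertion; the stilbene is attached last.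

Key step: step 3

Assumption (step 3): the facial sense at C3′ is taken from a lithium-chelate model (lithium bridging C3′ and the sulfinyl oxygen, p-tolyl on the far face, aldehyde entering on the lithium side), which calls for the (R)-sulfoxide; the enantiomeric sulfinate would be used in step 2 if the sense proved opposite.
Assumption (step 10): one enantiomer of Rh2(PTAD)4 is taken to give the (3S) centre; which one is to be established on the first run.
Assumption (materials): 2-bromo-4,6-dimethoxybenzaldehyde is taken as commercially available.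

**Step 1**
Reactants: 1 2-bromo-3-methoxybenzaldehyde; 2 (3,5-dimethoxyphenyl)boronic acid
Product: 4 2-bromo-1-[(3,5-dimethoxyphenyl)methyl]-3-methoxybenzene, via tosylhydrazone 3 (not isolated)
Conditions: TsNHNH2, dioxane, 80 °C; then 2, K2CO3, 110 °C
Reagents that add atoms: none
Why: Barluenga reductive coupling, in which the tosylhydrazone gives the diazoalkane with base, the boronic acid adds, the aryl group shifts from boron to carbon with loss of N2 and the benzylic boronic acid protodeboronates; no transition metal is present, so the aryl bromide should survive, and no stereocentre is formed.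

**Step 2**
Reactants: 4 2-bromo-1-[(3,5-dimethoxyphenyl)methyl]-3-methoxybenzene; 5 (1S,2R,5S)-menthyl (R)-4-methylbenzenesulfinate
Product: 7 (R)-1-[(3,5-dimethoxyphenyl)methyl]-3-methoxy-2-(4-methylbenzenesulfinyl)benzene, via arylmagnesium bromide 6 (not isolated)
Conditions: Mg, THF, 60 °C; then 5, THF, –40 to 0 °C
Reagents that add atoms: none
Why: Andersen sulfoxide synthesis, in which the aryl Grignard reagent displaces menthoxide from sulfur with inversion, so the sulfur stereocentre of 7 comes from the bought sulfinate.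

**Step 3**
Reactants: 7 (R)-1-[(3,5-dimethoxyphenyl)methyl]-3-methoxy-2-(4-methylbenzenesulfinyl)benzene; 8 4-methoxybenzaldehyde
Product: 11 (2R,3R)-3-(3,5-dimethoxyphenyl)-7-methoxy-2-(4-methoxyphenyl)-2,3-dihydro-1-benzofuran, via benzyllithium species 9 (not isolated), via lithium alkoxide 10 (not isolated)
Conditions: LiN(iPr)2 (LDA), THF, –78 °C; then 8, –78 °C; then DMPU, –78 to 40 °C
Reagents that add atoms: none
Why: Proposed new method: LiN(iPr)2 removes the doubly benzylic C3′–H of 7 to give the sulfinyl-chelated benzyllithium 9, which adds to the carbonyl carbon of 8 (C2′–C3′ bond), and the alkoxide 10 then attacks C7a′ in an addition–elimination that expels p-toluenesulfenate (C7a′–O1′ bond). The closest known reaction type is the anionic–anionic tandem of 2-(p-tolylsulfinyl)alkylbenzenes with imines, in which the amide nitrogen displaces the sulfinyl group to give indolines, together with the known 1,4-induction in additions of ortho-sulfinyl benzyl carbanions to aldehydes; the oxygen variant on a diarylmethane is new. The dihydrofuran ring closes by a 5-exo-trig ipso-substitution through a Meisenheimer-type adduct, with the sulfinyl group as nucleofuge and no donor para to C7a′ to disfavour the adduct. C3′ is set by the sulfur stereocentre through the lithium chelate, and C2′ by substrate control, since the aldol step is reversible and the alkoxide leading to the 2,3-trans ring should cyclise faster. The step needs benzylic rather than ortho deprotonation, which the chelating sulfinyl group and the acidity of the diarylmethane should secure, and it needs ring closure to outrun retro-aldol, which DMPU and warming are meant to secure. Any 2,3-cis isomer carried forward should converge on trans in step 11, where C2′ can equilibrate under acid.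

**Step 4**
Reactants: 11 (2R,3R)-3-(3,5-dimethoxyphenyl)-7-methoxy-2-(4-methoxyphenyl)-2,3-dihydro-1-benzofuran
Product: 12 2-[(2R,3R)-3-(3,5-dimethoxyphenyl)-7-methoxy-2-(4-methoxyphenyl)-2,3-dihydro-1-benzofuran-5-yl]-4,4,5,5-tetramethyl-1,3,2-dioxaborolane
Conditions: [Ir(cod)OMe]2, dtbpy, B2pin2, THF, 80 °C
Reagents that add atoms: bis(pinacolato)diboron, CC1(C)OB(OC1(C)C)B1OC(C)(C)C(C)(C)O1
Why: Iridium-catalysed aromatic C–H borylation under steric control, C5′–H being the only aromatic C–H in 11 without an ortho substituent; the stereocentres are not touched.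

**Step 5**
Reactants: 13 2-bromo-4,6-dimethoxybenzaldehyde
Product: 14 2-bromo-6-hydroxy-4-methoxybenzaldehyde
Conditions: BCl3, CH2Cl2, –78 to 0 °C; H2O
Reagents that add atoms: none
Why: Chelation-controlled aryl methyl ether cleavage, in which BCl3 bound to the aldehyde oxygen removes only the ortho methyl group.

**Step 6**
Reactants: 14 2-bromo-6-hydroxy-4-methoxybenzaldehyde; 15 4-methoxybenzyl chloride
Product: 16 2-bromo-4-methoxy-6-[(4-methoxyphenyl)methoxy]benzaldehyde
Conditions: K2CO3, DMF, 60 °C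
Reagents that add atoms: none
Why: Williamson ether synthesis on the phenoxide, which installs the benzylic CH2 that becomes C2 of unit A together with its aryl ring.

**Step 7**
Reactants: 12 2-[(2R,3R)-3-(3,5-dimethoxyphenyl)-7-methoxy-2-(4-methoxyphenyl)-2,3-dihydro-1-benzofuran-5-yl]-4,4,5,5-tetramethyl-1,3,2-dioxaborolane; 16 2-bromo-4-methoxy-6-[(4-methoxyphenyl)methoxy]benzaldehyde
Product: 17 {2-bromo-4-methoxy-6-[(4-methoxyphenyl)methoxy]phenyl}[(2R,3R)-3-(3,5-dimethoxyphenyl)-7-methoxy-2-(4-methoxyphenyl)-2,3-dihydro-1-benzofuran-5-yl]methanol (both carbinol epimers)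
Conditions: [Rh(cod)OH]2, KOH, dioxane/H2O, 80 °C
Reagents that add atoms: none
Why: Rhodium-catalysed 1,2-addition of an arylboron reagent to an aldehyde (Miyaura–Hayashi type), to which the aryl bromide should be inert; the new carbinol centre forms without control and is erased in step 8.

**Step 8**
Reactants: 17 the diarylmethanol above
Product: 18 {2-bromo-4-methoxy-6-[(4-methoxyphenyl)methoxy]phenyl}[(2R,3R)-3-(3,5-dimethoxyphenyl)-7-methoxy-2-(4-methoxyphenyl)-2,3-dihydro-1-benzofuran-5-yl]methanone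
Conditions: Dess–Martin periodinane, CH2Cl2, 23 °C
Reagents that add atoms: none
Why: Dess–Martin oxidation of a doubly benzylic alcohol to the diaryl ketone under near-neutral conditions that should leave the benzyl ether and the dihydrofuran untouched.

**Step 9**
Reactants: 18 the diaryl ketone above
Product: 19 hydrazone of ketone 18 (E/Z mixture)
Conditions: N2H4·H2O, AcOH (cat.), n-BuOH, 110 °C
Reagents that add atoms: hydrazine, NN
Why: Condensation of hydrazine with the ketone gives the free hydrazone as precursor of a donor/donor carbene, the C=N geometry being of no consequence.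

**Step 10**
Reactants: 19 hydrazone of ketone 18
Product: 21 (2R,3R)-5-[(2R,3S)-4-bromo-6-methoxy-2-(4-methoxyphenyl)-2,3-dihydro-1-benzofuran-3-yl]-3-(3,5-dimethoxyphenyl)-7-methoxy-2-(4-methoxyphenyl)-2,3-dihydro-1-benzofuran (unit A 2,3-cis), via diazo compound 20 (not isolated)
Conditions: MnO2, CH2Cl2, 0 °C; filtration; the Rh2(PTAD)4 enantiomer that gives the (3S) centre (PTAD = (1-adamantyl)(phthalimido)acetate), MeCN, 0 °C
Reagents that add atoms: none
Why: Oxidation to the diaryldiazomethane followed by rhodium-carbene 1,5-insertion into the benzylic ether C–H (donor/donor carbene C–H insertion), in which the chiral carboxylate ligands set C3 and the concerted insertion gives the 2,3-cis ring, the centres of unit B being too remote to interfere.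

**Step 11**
Reactants: 21 the cis hexamethyl ether above
Product: 22 (2R,3R)-5-[(2S,3S)-4-bromo-6-hydroxy-2-(4-hydroxyphenyl)-2,3-dihydro-1-benzofuran-3-yl]-3-(3,5-dihydroxyphenyl)-2-(4-hydroxyphenyl)-2,3-dihydro-1-benzofuran-7-ol
Conditions: BBr3, CH2Cl2, –78 to 23 °C; H2O
Reagents that add atoms: none
Why: BBr3 cleaves the six aryl methyl ethers and, by reversible ionisation of the C2–O1 bond to the para-oxygen-stabilised benzylic cation, should epimerise C2 to the thermodynamically preferred 2,3-trans ring while C3 stays fixed; unit B is already trans and no acid-sensitive stilbene is present yet.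

**Step 12**
Reactants: 22 the hexaphenol bromide above; 23 4-ethenylphenyl acetate (4-acetoxystyrene)
Product: 25 (2R,3R)-3-(3,5-dihydroxyphenyl)-5-{(2S,3S)-6-hydroxy-2-(4-hydroxyphenyl)-4-[(E)-2-(4-hydroxyphenyl)ethenyl]-2,3-dihydro-1-benzofuran-3-yl}-2-(4-hydroxyphenyl)-2,3-dihydro-1-benzofuran-7-ol (CNP0172909.1), via stilbene monoacetate 24 (not isolated)
Conditions: Pd(OAc)2, P(o-tol)3, Et3N, DMF, 100 °C; then K2CO3 (cat.), MeOH, 23 °C
Reagents that add atoms: none
Why: Mizoroki–Heck reaction at the aryl bromide gives the (E)-stilbene by syn insertion and syn β-hydride elimination with free phenols tolerated, and mild methanolysis then removes the acetate without acid, which avoids cyclisation of the stilbene onto the neighbouring arene.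

**Compound list**

1 | 2-bromo-3-methoxybenzaldehyde | COc1cccc(C=O)c1Br | starting material
2 | (3,5-dimethoxyphenyl)boronic acid | COc1cc(OC)cc(B(O)O)c1 | starting material
3 | N'-[(E)-(2-bromo-3-methoxyphenyl)methylidene]-4-methylbenzenesulfonohydrazide | COc1cccc(/C=N/NS(=O)(=O)c2ccc(C)cc2)c1Br | intermediate
4 | 2-bromo-1-[(3,5-dimethoxyphenyl)methyl]-3-methoxybenzene | COc1cc(OC)cc(Cc2cccc(OC)c2Br)c1 | intermediate
5 | (1S,2R,5S)-menthyl (R)-4-methylbenzenesulfinate | C[C@H]1CC[C@@H]([C@H](C1)O[S@@](=O)c2ccc(C)cc2)C(C)C | starting material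
6 | {2-[(3,5-dimethoxyphenyl)methyl]-6-methoxyphenyl}magnesium bromide | COc1cc(OC)cc(Cc2cccc(OC)c2[Mg]Br)c1 | intermediate
7 | (R)-1-[(3,5-dimethoxyphenyl)methyl]-3-methoxy-2-(4-methylbenzenesulfinyl)benzene | Cc1ccc(cc1)[S@@](=O)c1c(OC)cccc1Cc1cc(OC)cc(OC)c1 | intermediate
8 | 4-methoxybenzaldehyde | COc1ccc(C=O)cc1 | starting material
9 | {(3,5-dimethoxyphenyl){3-methoxy-2-[(R)-4-methylbenzenesulfinyl]phenyl}methyl}lithium | [Li]C(c1cc(OC)cc(OC)c1)c1cccc(OC)c1[S@](=O)c1ccc(C)cc1 | intermediate
10 | lithium (1R,2R)-2-(3,5-dimethoxyphenyl)-1-(4-methoxyphenyl)-2-{3-methoxy-2-[(R)-4-methylbenzenesulfinyl]phenyl}ethan-1-olate | [Li]O[C@@H](c1ccc(OC)cc1)[C@H](c1cc(OC)cc(OC)c1)c1cccc(OC)c1[S@](=O)c1ccc(C)cc1 | intermediate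
11 | (2R,3R)-3-(3,5-dimethoxyphenyl)-7-methoxy-2-(4-methoxyphenyl)-2,3-dihydro-1-benzofuran | c1cc(OC)c2c(c1)[C@@H](c1cc(OC)cc(OC)c1)[C@H](c1ccc(OC)cc1)O2 | intermediate
12 | 2-[(2R,3R)-3-(3,5-dimethoxyphenyl)-7-methoxy-2-(4-methoxyphenyl)-2,3-dihydro-1-benzofuran-5-yl]-4,4,5,5-tetramethyl-1,3,2-dioxaborolane | CC1(C)OB(OC1(C)C)c1cc(OC)c2c(c1)[C@@H](c1cc(OC)cc(OC)c1)[C@H](c1ccc(OC)cc1)O2 | intermediate
13 | 2-bromo-4,6-dimethoxybenzaldehyde | COc1cc(Br)c(C=O)c(OC)c1 | starting material
14 | 2-bromo-6-hydroxy-4-methoxybenzaldehyde | COc1cc(O)c(C=O)c(Br)c1 | intermediate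
15 | 4-methoxybenzyl chloride | COc1ccc(CCl)cc1 | starting material
16 | 2-bromo-4-methoxy-6-[(4-methoxyphenyl)methoxy]benzaldehyde | COc1ccc(COc2cc(OC)cc(Br)c2C=O)cc1 | intermediate
17 | {2-bromo-4-methoxy-6-[(4-methoxyphenyl)methoxy]phenyl}[(2R,3R)-3-(3,5-dimethoxyphenyl)-7-methoxy-2-(4-methoxyphenyl)-2,3-dihydro-1-benzofuran-5-yl]methanol | OC(c1c(Br)cc(OC)cc1OCc1ccc(OC)cc1)c1cc(OC)c2c(c1)[C@@H](c1cc(OC)cc(OC)c1)[C@H](c1ccc(OC)cc1)O2 | intermediate
18 | {2-bromo-4-methoxy-6-[(4-methoxyphenyl)methoxy]phenyl}[(2R,3R)-3-(3,5-dimethoxyphenyl)-7-methoxy-2-(4-methoxyphenyl)-2,3-dihydro-1-benzofuran-5-yl]methanone | O=C(c1c(Br)cc(OC)cc1OCc1ccc(OC)cc1)c1cc(OC)c2c(c1)[C@@H](c1cc(OC)cc(OC)c1)[C@H](c1ccc(OC)cc1)O2 | intermediate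
19 | hydrazone of ketone 18 | NN=C(c1c(Br)cc(OC)cc1OCc1ccc(OC)cc1)c1cc(OC)c2c(c1)[C@@H](c1cc(OC)cc(OC)c1)[C@H](c1ccc(OC)cc1)O2 | intermediate
20 | diaryldiazomethane from 19 | [N-]=[N+]=C(c1c(Br)cc(OC)cc1OCc1ccc(OC)cc1)c1cc(OC)c2c(c1)[C@@H](c1cc(OC)cc(OC)c1)[C@H](c1ccc(OC)cc1)O2 | intermediate
21 | (2R,3R)-5-[(2R,3S)-4-bromo-6-methoxy-2-(4-methoxyphenyl)-2,3-dihydro-1-benzofuran-3-yl]-3-(3,5-dimethoxyphenyl)-7-methoxy-2-(4-methoxyphenyl)-2,3-dihydro-1-benzofuran | Brc1cc(OC)cc2c1[C@H](c1cc(OC)c3c(c1)[C@@H](c1cc(OC)cc(OC)c1)[C@H](c1ccc(OC)cc1)O3)[C@H](c1ccc(OC)cc1)O2 | intermediate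
22 | (2R,3R)-5-[(2S,3S)-4-bromo-6-hydroxy-2-(4-hydroxyphenyl)-2,3-dihydro-1-benzofuran-3-yl]-3-(3,5-dihydroxyphenyl)-2-(4-hydroxyphenyl)-2,3-dihydro-1-benzofuran-7-ol | Brc1cc(O)cc2c1[C@H](c1cc(O)c3c(c1)[C@@H](c1cc(O)cc(O)c1)[C@H](c1ccc(O)cc1)O3)[C@@H](c1ccc(O)cc1)O2 | intermediate
23 | 4-ethenylphenyl acetate | CC(=O)Oc1ccc(C=C)cc1 | starting material
24 | 4-[(E)-2-{(2S,3S)-3-[(2R,3R)-3-(3,5-dihydroxyphenyl)-7-hydroxy-2-(4-hydroxyphenyl)-2,3-dihydro-1-benzofuran-5-yl]-6-hydroxy-2-(4-hydroxyphenyl)-2,3-dihydro-1-benzofuran-4-yl}ethenyl]phenyl acetate | CC(=O)Oc1ccc(/C=C/c2cc(O)cc3c2[C@H](c2cc(O)c4c(c2)[C@@H](c2cc(O)cc(O)c2)[C@H](c2ccc(O)cc2)O4)[C@@H](c2ccc(O)cc2)O3)cc1 | intermediate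
25 | (2R,3R)-3-(3,5-dihydroxyphenyl)-5-{(2S,3S)-6-hydroxy-2-(4-hydroxyphenyl)-4-[(E)-2-(4-hydroxyphenyl)ethenyl]-2,3-dihydro-1-benzofuran-3-yl}-2-(4-hydroxyphenyl)-2,3-dihydro-1-benzofuran-7-ol (CNP0172909.1) | Oc1ccc(/C=C/c2cc(O)cc3c2[C@H](c2cc(O)c4c(c2)[C@@H](c2cc(O)cc(O)c2)[C@H](c2ccc(O)cc2)O4)[C@@H](c2ccc(O)cc2)O3)cc1 | target

**Step count and risks**

Total: 12 steps. Longest linear sequence: 10 steps (steps 1–4 and 7–12).

Step 3 (Proposed new method) is the most likely to fail. The lithium alkoxide may revert by retro-aldol faster than it displaces the sulfinyl group from the electron-rich ring, or the benzhydryl-type anion may add with poor facial control. The fallback sets out from 7 and returns at 11, using known reactions only. The benzyllithium is generated as before, treated with 8 and quenched at –78 °C, the known addition of ortho-sulfinyl benzyl carbanions to aldehydes, to give hydroxy sulfoxide F1; C2′ epimers may be carried on, since C2′ equilibrates later. Sulfoxide–magnesium exchange with iPrMgCl·LiCl (2.2 equiv, THF, –50 °C) and an iodine quench give iodo alcohol F2. Intramolecular Ullmann etherification (CuI, 1,10-phenanthroline, Cs2CO3, toluene, 110 °C) then closes the aryl ether with retention at both centres to give 11.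

Step 10 is the second risk. The carbene centre carries a di-ortho-substituted ring, so facial control by the catalyst may erode, and the hindered ketone may already resist condensation in step 9 so that the carbene is never reached. The fallback sets out from 17 and returns at 22 without a carbene. Treatment of 17 with sodium 4-methylbenzenesulfinate and CF3CO2H in CH2Cl2 should remove the 4-methoxybenzyl ether and convert the benzhydrol into sulfone phenol F3, a base-triggered ortho-quinone methide precursor. Cs2CO3 and (2S,5S)-1-[(4-methoxyphenyl)methyl]-2,5-dimethylthiolan-1-ium tetrafluoroborate in CH2Cl2 should then give the trans hexamethyl ether F4 directly, by the known trans-selective formal [4+1] annulation of a sulfonium benzylide with an ortho-quinone methide; the sulfide enantiomer is taken to deliver (2S,3S). BBr3 demethylation of F4 gives 22.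

Step 12 is the third risk. The free phenoxides may inhibit the palladium catalyst at the hindered bromide, and the electron-rich product may degrade oxidatively under base at 100 °C. The fallback sets out from 22 and returns at 25. Peracetylation (Ac2O, pyridine, 23 °C) gives hexaacetate F5, the Heck reaction with 23 under the same catalyst gives heptaacetate F6, and global methanolysis (K2CO3, MeOH, 0 °C) gives 25.

**Further compounds**

F1 | step 3 | (1R,2R)-2-(3,5-dimethoxyphenyl)-1-(4-methoxyphenyl)-2-{3-methoxy-2-[(R)-4-methylbenzenesulfinyl]phenyl}ethan-1-ol | O[C@@H](c1ccc(OC)cc1)[C@H](c1cc(OC)cc(OC)c1)c1cccc(OC)c1[S@](=O)c1ccc(C)cc1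
F2 | step 3 | (1R,2R)-2-(3,5-dimethoxyphenyl)-2-(2-iodo-3-methoxyphenyl)-1-(4-methoxyphenyl)ethan-1-ol | O[C@@H](c1ccc(OC)cc1)[C@H](c1cc(OC)cc(OC)c1)c1cccc(OC)c1I
F3 | step 10 | 3-bromo-2-{[(2R,3R)-3-(3,5-dimethoxyphenyl)-7-methoxy-2-(4-methoxyphenyl)-2,3-dihydro-1-benzofuran-5-yl](4-methylbenzenesulfonyl)methyl}-5-methoxyphenol | Cc1ccc(cc1)S(=O)(=O)C(c1c(Br)cc(OC)cc1O)c1cc(OC)c2c(c1)[C@@H](c1cc(OC)cc(OC)c1)[C@H](c1ccc(OC)cc1)O2
F4 | step 10 | (2R,3R)-5-[(2S,3S)-4-bromo-6-methoxy-2-(4-methoxyphenyl)-2,3-dihydro-1-benzofuran-3-yl]-3-(3,5-dimethoxyphenyl)-7-methoxy-2-(4-methoxyphenyl)-2,3-dihydro-1-benzofuran | Brc1cc(OC)cc2c1[C@H](c1cc(OC)c3c(c1)[C@@H](c1cc(OC)cc(OC)c1)[C@H](c1ccc(OC)cc1)O3)[C@@H](c1ccc(OC)cc1)O2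
F5 | step 12 | hexaacetate of 22 | Brc1cc(OC(C)=O)cc2c1[C@H](c1cc(OC(C)=O)c3c(c1)[C@@H](c1cc(OC(C)=O)cc(OC(C)=O)c1)[C@H](c1ccc(OC(C)=O)cc1)O3)[C@@H](c1ccc(OC(C)=O)cc1)O2
F6 | step 12 | heptaacetate of 25 | CC(=O)Oc1ccc(/C=C/c2cc(OC(C)=O)cc3c2[C@H](c2cc(OC(C)=O)c4c(c2)[C@@H](c2cc(OC(C)=O)cc(OC(C)=O)c2)[C@H](c2ccc(OC(C)=O)cc2)O4)[C@@H](c2ccc(OC(C)=O)cc2)O3)cc1
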